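## Analysis of the target

Plakortone L (21) is a cis-fused 2,6-dioxabicyclo[3.3.0]octan-3-one: a γ-lactone (O, C1, C2, C3, C4) and a tetrahydrofuran (O, C3, C4, C5, C6) share the C3–C4 bond. The numbering used throughout is C1 (lactone carbonyl), C2 (lactone CH2), C3 (fusion CH on the ether oxygen), C4 (fusion carbon with a methyl group and the lactone oxygen), C5 (ring CH2), C6 (ether carbon with a methyl group and the chain) and C7–C18 (twelve CH2 groups ending in phenyl). The three stereocentres C3, C4 and C6 are all S. C3 and C4 are cis by necessity; C6 is related to them only across the ring, with its methyl group on the face of the lactone and the chain on the other face. Two of the three centres are fully substituted carbinol carbons, and at C6 the two carbon substituents differ only beyond their first atom, so any reaction that sets C6 by choosing a face must tell methyl from an unbranched alkyl chain. The lactone is the only reactive group in the target, but every intermediate with a ketone at C4 can epimerise at C3 and can lose the ring oxygen by β-elimination. The strategy rests on two readings of the tetrahydrofuran ring. C6 carries O, CH3 and CH2R, the pattern of the carbinol carbon of 14-phenyltetradecan-2-ol with its hydrogen replaced by C5. C3, with its ether oxygen, its CH2C(=O) arm and the oxidised C4 next to it, is the carbinol carbon of an O-alkylated malic acid. The ring is therefore a secondary–secondary ether closed by one C–C bond, C5–C6, at the C6–H position.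

## Retrosynthetic reasoning

**21 to 19.** The lactone O–C1 bond and the C4–CH3 bond are cut together, giving keto ester 19. C4 is the one centre that can be made from a planar carbon directly next to an existing stereocentre. The forward step must deliver a methyl nucleophile to the C4 carbonyl on the face away from the C3 arm. The alkoxide of 20 then lies beside the CH2CO2Me group and closes the lactone itself. An alkoxide on the other face cannot lactonise, so ring closure also separates the two outcomes.

**19 to 18.** The C5–C6 bond is cut, opening the ring to diazoketone 18; C5 becomes the diazo carbon and C6 regains a hydrogen. Cutting O–C6 or O–C3 instead would require building a tertiary ether or selecting a face at C6. Cutting C5–C6 makes C6 the carbinol carbon of a simple secondary ether whose configuration can be bought. The forward step must form a C–C bond at an electron-rich C–H bond lying 1,5 to a metal carbenoid, with retention. It gives one ring, one skeletal bond and the quaternary centre.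

**18 to 16.** The C4–C5 bond is cut: the activated carboxyl group of acid 16 (as 17) acylates a one-carbon diazo reagent. C5 enters last, and the forward step must leave C3 and the methyl ester alone.

**16 to 12 and 13.** Acid 16 is imide 14 with the auxiliary removed (through 15). In 14 the C2–C3 bond is cut to the enolate of glycolate imide 12 and methyl bromoacetate 13. This step creates C3 under control of auxiliary 10. It also makes the two carboxyl carbons different from the outset: C4 is an imide and C1 a methyl ester, so no later selective hydrolysis is needed.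

**12 to 7, 8 and 10.** The N–acyl bond is cut to acid 9 and oxazolidinone 10 (through 11). The O–C3 ether bond of 9 is cut to alcohol 7 and bromoacetic acid 8. The hindered partner acts as the nucleophile at a primary carbon with no β-hydrogen, and the C6–O bond of 7 is never broken.

**7 to 4 and 5.** The C7–C8 bond is cut to Grignard reagent 6 (from bromide 4) and epoxide 5. Epoxide 5 supplies C6, its methyl group, C7 and the S configuration, since only its CH2 carbon is attacked.

**4 to 1 and 2.** The C–Br bond of 4 comes from anti-Markovnikov hydrobromination of alkene 3. The aryl–alkyl bond of 3 is cut to Grignard reagent 1 and bromoalkene 2.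

## Alternatives that were turned down

**Alternative 1:** Cyclobutanone route.
- **Disconnection:** the lactone is taken back by a retro-Baeyer–Villiger step to a cyclobutanone (O–C4 becomes C1–C4). The four-membered ring is then cut across C2–C3 and C1–C4 into dihydrofuran A1 and dichloroketene A2. In A1, C6 is already quaternary and a silyloxymethyl group stands in for the chain.
- **Forward key step:** [2+2] cycloaddition of A2 across the enol ether C3=C4 of A1. The ketene carbonyl carbon bonds to the nucleophilic C4 and the CCl2 carbon to C3, giving the cis-fused dichlorocyclobutanone A3. Zinc dechlorination and peracid ring expansion with migration of the quaternary C4 would follow.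
- **For it:** the ring fusion and the quaternary C4 arise together and are cis by necessity, with no addition to a hindered ketone. The regiochemistry of both the cycloaddition and the oxygen insertion is dependable.
- **Against it:** the face of the enol ether is chosen by C6, where methyl must be told from a CH2OSi group whose bulk sits several atoms away. A1 needs its own enantioselective synthesis of a tertiary ether and is an acid-labile enol ether. The chain must still be grown afterwards from a neopentyl-type carbon (desilylation, oxidation, olefination, hydrogenation) in the presence of the lactone, giving well over ten steps.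
- **Comparison:** on C4 this plan is stronger than the chosen one, which depends on face-selective methyl addition to 19. The chosen route offers a C3/C6 relation built from two separately made centres and transferred stereospecifically, a chain present from step 1, and fewer steps.

**Alternative 2:** Prins cascade.
- **Disconnection:** O–C6, C5–C6 and O(lactone)–C4 are cut at once. This gives the β-hydroxy ester A4, whose isopropenyl group holds C4, C5 and the C4 methyl, and the alkynyl ketal A5, which holds C6 with its methyl and the chain as an alkyne.
- **Forward key step:** a silyl triflate exchanges the C3 hydroxyl of A4 into ketal A5. The oxocarbenium ion at C6 is attacked by alkene carbon C5, and the tertiary cation at C4 is captured by the tert-butyl ester with loss of isobutene, giving lactone A6. Hydrogenation of the triple bond would finish.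
- **For it:** both rings, three bonds and two stereocentres form in one operation from two small fragments. The chain enters convergently, the lactone can only close cis, and the total is perhaps six steps, clearly shorter than the chosen route. Alkynyl also differs from methyl more than an alkyl chain does.
- **Against it:** the ring closes by a five-membered Prins-type cyclisation onto a ketone-derived oxocarbenium ion, less favourable than the six-membered case. It competes with oxonia-Cope scrambling, proton loss from the tertiary cation and early loss of the tert-butyl ester, and the propargylic cation can react at its alkyne terminus. Above all, C6 is set by how methyl and alkynyl arrange in a cationic transition state for which no secure model exists.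
- **Comparison:** superior in step economy and convergence. The chosen route gives this up for a C6 centre bought with epoxide 5 and carried into the ring by a stereospecific insertion.

**Alternative 3:** Palladium carboetherification.
- **Disconnection:** the O–C6 and C7–C8 bonds are cut. This gives diol A7, which carries C3 and C4 complete and a 1,1-disubstituted alkene C6=C7, and the alkenyl bromide A8 as the rest of the chain.
- **Forward key step:** carboetherification with a zerovalent palladium catalyst, a bisphosphine and a tert-butoxide base. Oxidative addition of A8, exchange of bromide for the C3 alkoxide, syn insertion of the alkene into the Pd–O bond and C–C reductive elimination give tetrahydrofuran A9. Hydrogenation, desilylation and oxidation of the primary alcohol onto the tertiary hydroxyl would complete the lactone.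
- **For it:** ring closure and chain attachment coincide, so chain analogues need only another bromide; the chosen route cannot match this. The alkylpalladium intermediate at C7 has no β-hydrogen on C6. The usual preference of this reaction for placing the new CH2R group trans to the substituent on the carbinol carbon points to the right C6 configuration.
- **Against it:** 1,1-disubstituted alkenes insert slowly and less selectively, and the step must create a quaternary centre beside a free tertiary alcohol, with Heck coupling of A8 competing. A7 needs a multi-step enantioselective synthesis of two adjacent carbinol centres. Three redox or protecting-group steps follow.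
- **Comparison:** similar in length and better in modularity. C6 is again set by diastereoselection, whereas the chosen insertion transfers a preformed centre with retention.

Key step: step 9

Remark on the chemistry: C1–C4 are assembled on a glycolate (steps 4–7) and not taken from a malic ester. Displacing a malic ester sulfonate with the alkoxide of 7 would compete with elimination to the fumarate, and the two ester groups of a dialkyl 2-alkoxysuccinate cannot be told apart reliably by hydrolysis.

## Route

Step 1
Reactants: 1 phenylmagnesium bromide; 2 11-bromoundec-1-ene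
Product: 3 (undec-10-en-1-yl)benzene
Conditions: FeCl3 (5 mol %), TMEDA, THF, 0 °C, slow addition of 1
Reagents that add atoms: none
Why: Iron-catalysed Kumada-type (Kochi) coupling of an aryl Grignard reagent with a primary alkyl bromide; TMEDA holds back β-hydride elimination and homocoupling, and the remote terminal alkene is a spectator.

Step 2
Reactants: 3 (undec-10-en-1-yl)benzene
Product: 4 (11-bromoundecyl)benzene
Conditions: HBr (g), dibenzoyl peroxide (cat.), hexane, 0 °C to rt
Reagents that add atoms: hydrogen bromide, Br
Why: Kharasch radical-chain hydrobromination: the bromine atom adds to the terminal carbon and the secondary radical takes hydrogen from HBr, so the bromide ends up primary; the non-polar medium suppresses ionic Markovnikov addition.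

Step 3
Reactants: 4 (11-bromoundecyl)benzene; 5 (S)-2-methyloxirane
Product: 7 (2S)-14-phenyltetradecan-2-ol, via (11-phenylundecyl)magnesium bromide 6 (not isolated)
Conditions: Mg, THF, reflux; then CuI (copper iodide, 10 mol %), 5, THF, −30 to 0 °C
Reagents that add atoms: none
Why: Grignard formation followed by copper-catalysed SN2 opening of the terminal epoxide at its CH2 carbon; no bond to the stereocentre of 5 is broken, so the later C6 stays S.

Step 4
Reactants: 7 (2S)-14-phenyltetradecan-2-ol; 8 bromoacetic acid
Product: 9 {[(2S)-14-phenyltetradecan-2-yl]oxy}acetic acid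
Conditions: NaH (3 equiv), THF, 0 °C; then 8, 0 °C to reflux; aq. HCl
Reagents that add atoms: none
Why: Williamson ether synthesis: the sodium alkoxide of 7 displaces bromide from the carboxylate of 8 at a primary carbon without β-hydrogens, so neither elimination nor any change at C6 is possible.

Step 5
Reactants: 9 {[(2S)-14-phenyltetradecan-2-yl]oxy}acetic acid; 10 (4R)-4-benzyl-1,3-oxazolidin-2-one
Product: 12 (4R)-4-benzyl-3-({[(2S)-14-phenyltetradecan-2-yl]oxy}acetyl)-1,3-oxazolidin-2-one, via mixed pivalic anhydride 11 (not isolated)
Conditions: PivCl, Et3N, THF, −20 °C; then LiCl, 10, −20 °C to rt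
Reagents that add atoms: none
Why: N-acylation of an Evans oxazolidinone through the mixed pivalic anhydride with LiCl/Et3N activation; the tert-butyl group steers attack to the glycolyl carbonyl.

Step 6
Reactants: 12 (4R)-4-benzyl-3-({[(2S)-14-phenyltetradecan-2-yl]oxy}acetyl)-1,3-oxazolidin-2-one; 13 methyl bromoacetate
Product: 14 methyl (3S)-4-[(4R)-4-benzyl-2-oxo-1,3-oxazolidin-3-yl]-4-oxo-3-{[(2S)-14-phenyltetradecan-2-yl]oxy}butanoate
Conditions: NaN(SiMe3)2, THF, −78 °C; then 13, −78 to −45 °C
Reagents that add atoms: none
Why: Evans-type asymmetric alkylation of a glycolate imide: the chelated Z sodium enolate is screened on one face by the benzyl group of the (R)-auxiliary, and the reactive α-bromo ester enters from the other, setting C3 as S. The step forms the C2–C3 bond and leaves the two carboxyl termini differentiated.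

Step 7
Reactants: 14 methyl (3S)-4-[(4R)-4-benzyl-2-oxo-1,3-oxazolidin-3-yl]-4-oxo-3-{[(2S)-14-phenyltetradecan-2-yl]oxy}butanoate
Product: 16 (2S)-4-methoxy-4-oxo-2-{[(2S)-14-phenyltetradecan-2-yl]oxy}butanoic acid, via peroxy acid 15 (not isolated)
Conditions: LiOH, H2O2, THF/H2O, 0 °C; then aq. Na2SO3; aq. HCl to pH 3
Reagents that add atoms: hydrogen peroxide, OO
Why: Hydroperoxide cleavage of an N-acyl oxazolidinone: the α-effect nucleophile attacks the exocyclic imide carbonyl far faster than the methyl ester is saponified at 0 °C, and sulfite reduces peracid 15. C3 is not enolised under these conditions.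

Step 8
Reactants: 16 (2S)-4-methoxy-4-oxo-2-{[(2S)-14-phenyltetradecan-2-yl]oxy}butanoic acid
Product: 18 methyl (3S)-5-diazo-4-oxo-3-{[(2S)-14-phenyltetradecan-2-yl]oxy}pentanoate, via mixed carbonic anhydride 17 (not isolated)
Conditions: i-BuOCOCl, N-methylmorpholine, THF, −20 °C; then CH2N2, Et2O, −20 °C to rt
Reagents that add atoms: diazomethane, C=[N+]=[N-]
Why: Acylation of diazomethane by a mixed carbonic anhydride (first stage of an Arndt–Eistert sequence): attack occurs at the more electrophilic acyl carbonyl and the carbonate fragment takes up the proton. No base strong enough to epimerise C3 is present.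

Step 9
Reactants: 18 methyl (3S)-5-diazo-4-oxo-3-{[(2S)-14-phenyltetradecan-2-yl]oxy}pentanoate
Product: 19 methyl 2-[(2S,5S)-5-methyl-3-oxo-5-(12-phenyldodecyl)oxolan-2-yl]acetate
Conditions: Rh2(OAc)4 (2 mol %), CH2Cl2, rt, slow addition of 18
Reagents that add atoms: none
Why: Dirhodium tetraacetate, a divalent rhodium paddlewheel, takes up the diazo carbon of 18, N2 leaves and an electrophilic carbenoid results at C5. The carbenoid carbon meets the C6–H bond, which lies 1,5 to it through C4, C3 and the ether oxygen, and in a concerted three-centre transition state the C5–C6 bond forms as hydrogen passes to C5 and the catalyst is released. The closest known reaction type is the dirhodium-catalysed intramolecular C–H insertion of α-alkoxy α'-diazoketones next to the ether oxygen, which gives 3-oxotetrahydrofurans. The tetrahydrofuran ring O–C3–C4–C5–C6 is closed by 1,5 insertion, C–C bond formation through a five-membered-ring transition state. C6 becomes quaternary with retention, because the new bond forms on the face that hydrogen leaves, so its configuration is that of 7 and hence of 5. The step needs site selectivity for C6–H, secured because this bond is tertiary, activated by the adjacent oxygen and the only one that closes a five-membered ring. The C7 and C6-methyl hydrogens would give six-membered rings, the deactivated C2 hydrogens a four-membered ring, the ether oxygen a four-membered ylide and the weakly nucleophilic ester carbonyl a six-membered ylide. C3 is untouched under these neutral conditions, and slow addition keeps carbenoid dimerisation down.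

Step 10
Reactants: 19 methyl 2-[(2S,5S)-5-methyl-3-oxo-5-(12-phenyldodecyl)oxolan-2-yl]acetate
Product: 21 plakortone L [(3aS,5S,6aS)-5,6a-dimethyl-5-(12-phenyldodecyl)tetrahydrofuro[3,2-b]furan-2(3H)-one], via hydroxy ester alkoxide 20 (not isolated)
Conditions: MeMgBr, CeCl3, THF, −78 to 0 °C
Reagents that add atoms: methylmagnesium bromide, C[Mg]Br
Why: Organocerium (Imamoto) 1,2-addition, chosen because the reagent is nucleophilic but weakly basic and prefers the ketone to the ester. Methyl should attack C4 anti to the adjacent C3 arm, so the alkoxide of 20 is cis to CH2CO2Me and closes the γ-lactone by 5-exo-trig acyl substitution with loss of methoxide. C4 is thus set by 1,2-induction from C3, and an alkoxide on the other face could not lactonise and would remain a separable hydroxy ester.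

## Compound list

1 | phenylmagnesium bromide | Br[Mg]c1ccccc1 | starting material
2 | 11-bromoundec-1-ene | C=CCCCCCCCCCBr | starting material
3 | (undec-10-en-1-yl)benzene | C=CCCCCCCCCCc1ccccc1 | intermediate
4 | (11-bromoundecyl)benzene | BrCCCCCCCCCCCc1ccccc1 | intermediate
5 | (S)-2-methyloxirane | C[C@H]1CO1 | starting material
6 | (11-phenylundecyl)magnesium bromide | Br[Mg]CCCCCCCCCCCc1ccccc1 | intermediate
7 | (2S)-14-phenyltetradecan-2-ol | C[C@H](O)CCCCCCCCCCCCc1ccccc1 | intermediate
8 | bromoacetic acid | OC(=O)CBr | starting material
9 | {[(2S)-14-phenyltetradecan-2-yl]oxy}acetic acid | C[C@H](OCC(=O)O)CCCCCCCCCCCCc1ccccc1 | intermediate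
10 | (4R)-4-benzyl-1,3-oxazolidin-2-one | O=C1N[C@H](Cc2ccccc2)CO1 | starting material
11 | 2,2-dimethylpropanoic {[(2S)-14-phenyltetradecan-2-yl]oxy}acetic anhydride | C[C@H](OCC(=O)OC(=O)C(C)(C)C)CCCCCCCCCCCCc1ccccc1 | intermediate
12 | (4R)-4-benzyl-3-({[(2S)-14-phenyltetradecan-2-yl]oxy}acetyl)-1,3-oxazolidin-2-one | C[C@H](OCC(=O)N1[C@H](Cc2ccccc2)COC1=O)CCCCCCCCCCCCc1ccccc1 | intermediate
13 | methyl bromoacetate | COC(=O)CBr | starting material
14 | methyl (3S)-4-[(4R)-4-benzyl-2-oxo-1,3-oxazolidin-3-yl]-4-oxo-3-{[(2S)-14-phenyltetradecan-2-yl]oxy}butanoate | O=C1OC[C@@H](Cc2ccccc2)N1C(=O)[C@H](CC(=O)OC)O[C@@H](C)CCCCCCCCCCCCc1ccccc1 | intermediate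
15 | (2S)-4-methoxy-4-oxo-2-{[(2S)-14-phenyltetradecan-2-yl]oxy}butaneperoxoic acid | OOC(=O)[C@H](CC(=O)OC)O[C@@H](C)CCCCCCCCCCCCc1ccccc1 | intermediate
16 | (2S)-4-methoxy-4-oxo-2-{[(2S)-14-phenyltetradecan-2-yl]oxy}butanoic acid | OC(=O)[C@H](CC(=O)OC)O[C@@H](C)CCCCCCCCCCCCc1ccccc1 | intermediate
17 | (2S)-4-methoxy-4-oxo-2-{[(2S)-14-phenyltetradecan-2-yl]oxy}butanoic 2-methylpropyl carbonic anhydride | CC(C)COC(=O)OC(=O)[C@H](CC(=O)OC)O[C@@H](C)CCCCCCCCCCCCc1ccccc1 | intermediate
18 | methyl (3S)-5-diazo-4-oxo-3-{[(2S)-14-phenyltetradecan-2-yl]oxy}pentanoate | [N-]=[N+]=CC(=O)[C@H](CC(=O)OC)O[C@@H](C)CCCCCCCCCCCCc1ccccc1 | intermediate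
19 | methyl 2-[(2S,5S)-5-methyl-3-oxo-5-(12-phenyldodecyl)oxolan-2-yl]acetate | C[C@]1(CCCCCCCCCCCCc2ccccc2)CC(=O)[C@H](CC(=O)OC)O1 | intermediate
20 | methyl 2-[(2S,3S,5S)-3-hydroxy-3,5-dimethyl-5-(12-phenyldodecyl)oxolan-2-yl]acetate, formed as its metal alkoxide | C[C@]1(CCCCCCCCCCCCc2ccccc2)C[C@](C)(O)[C@H](CC(=O)OC)O1 | intermediate
21 | plakortone L, (3aS,5S,6aS)-5,6a-dimethyl-5-(12-phenyldodecyl)tetrahydrofuro[3,2-b]furan-2(3H)-one | C[C@]1(CCCCCCCCCCCCc2ccccc2)C[C@]2(C)OC(=O)C[C@@H]2O1 | target

## Step count and least certain steps

Total: 10 steps. Longest linear sequence: 10 steps (from 1 and 2 to 21). Compounds 1, 2, 5, 8, 10 and 13 are bought.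

**Step 9 (key step).** The carbenoid may be captured by the ester carbonyl oxygen (six-membered carbonyl ylide) or may dimerise, and insertion into the congested tertiary C–H bond may be slow. Product 19 may lose C3 configuration by enolisation, or open by β-elimination of the ring oxygen, during purification; it should be carried on quickly.
Fallback: switch to an acceptor/acceptor carbenoid with a removable ester, which is less reactive and more selective for C–H insertion. Setting out from acid 16, activation with carbonyldiimidazole and C-acylation of Mg(O2CCH2CO2Bn)2 (Masamune–Brooks) should give 1-benzyl 6-methyl (4S)-3-oxo-4-{[(2S)-14-phenyltetradecan-2-yl]oxy}hexanedioate F1. Regitz diazo transfer (4-acetamidobenzenesulfonyl azide, Et3N) should give 1-benzyl 6-methyl (4S)-2-diazo-3-oxo-4-{[(2S)-14-phenyltetradecan-2-yl]oxy}hexanedioate F2. Rh2(OAc)4 in CH2Cl2 at reflux should give benzyl (2S,5S)-5-(2-methoxy-2-oxoethyl)-2-methyl-4-oxo-2-(12-phenyldodecyl)oxolane-3-carboxylate F3. Hydrogenolysis (H2, Pd/C) should give (2S,5S)-5-(2-methoxy-2-oxoethyl)-2-methyl-4-oxo-2-(12-phenyldodecyl)oxolane-3-carboxylic acid F4, which loses CO2 on gentle warming and returns to the route at 19.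

**Step 10.** Facial selectivity may be poor, because the C6 chain sits on the face anti to the C3 arm and partly offsets the 1,2-bias. Enolisation may also lead to epimerisation at C3 or ring opening.
Fallback: set C4 by ring constraint instead of by face selection. Setting out from 19, Takai–Lombardo methylenation (Zn, CH2Br2, TiCl4) should give methyl 2-[(2S,5S)-5-methyl-3-methylidene-5-(12-phenyldodecyl)oxolan-2-yl]acetate F5. Hydrolysis with LiOH should give 2-[(2S,5S)-5-methyl-3-methylidene-5-(12-phenyldodecyl)oxolan-2-yl]acetic acid F6. Iodolactonisation (I2, NaHCO3) can only close cis at the tertiary C4 and should give (3aS,5S,6aS)-6a-(iodomethyl)-5-methyl-5-(12-phenyldodecyl)tetrahydrofuro[3,2-b]furan-2(3H)-one F7. Radical deiodination (Bu3SnH, AIBN) returns to the route at 21.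

**Step 6.** Alkylation may be slow with the bulky secondary alkoxy group, so the sodium enolate may decompose (loss of the oxazolidinone) or be quenched by proton transfer to the bromo ester.
Fallback: use the most reliable electrophile for glycolate imides and unveil the ester oxidatively. Setting out from 12, NaN(SiMe3)2 and allyl iodide should give (4R)-4-benzyl-3-[(2S)-2-{[(2S)-14-phenyltetradecan-2-yl]oxy}pent-4-enoyl]-1,3-oxazolidin-2-one F8. Ozonolysis (O3, then PPh3) should give (3S)-4-[(4R)-4-benzyl-2-oxo-1,3-oxazolidin-3-yl]-4-oxo-3-{[(2S)-14-phenyltetradecan-2-yl]oxy}butanal F9. Pinnick oxidation (NaClO2) should give (3S)-4-[(4R)-4-benzyl-2-oxo-1,3-oxazolidin-3-yl]-4-oxo-3-{[(2S)-14-phenyltetradecan-2-yl]oxy}butanoic acid F10. Methylation with Me3SiCHN2/MeOH returns to the route at 14.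

**Step 7.** The methyl ester may be partly saponified during removal of the auxiliary, giving the diacid.
Fallback: replace hydrolysis by transesterification and hydrogenolysis. Setting out from 14, LiOBn in THF at −20 °C should give 1-benzyl 4-methyl (2S)-2-{[(2S)-14-phenyltetradecan-2-yl]oxy}butanedioate F11. Hydrogenolysis (H2, Pd/C) returns to the route at 16.

**Step 2.** Ionic Markovnikov addition may compete if radical initiation is inefficient, giving a secondary bromide that is hard to separate.
Fallback: hydroboration and bromination. Setting out from 3, 9-BBN then NaOH/H2O2 should give 11-phenylundecan-1-ol F12. Appel bromination (CBr4, PPh3) returns to the route at 4.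

## Further compounds

F1 | step 9 | 1-benzyl 6-methyl (4S)-3-oxo-4-{[(2S)-14-phenyltetradecan-2-yl]oxy}hexanedioate | O=C(OCc1ccccc1)CC(=O)[C@H](CC(=O)OC)O[C@@H](C)CCCCCCCCCCCCc1ccccc1
F2 | step 9 | 1-benzyl 6-methyl (4S)-2-diazo-3-oxo-4-{[(2S)-14-phenyltetradecan-2-yl]oxy}hexanedioate | O=C(OCc1ccccc1)C(=[N+]=[N-])C(=O)[C@H](CC(=O)OC)O[C@@H](C)CCCCCCCCCCCCc1ccccc1
F3 | step 9 | benzyl (2S,5S)-5-(2-methoxy-2-oxoethyl)-2-methyl-4-oxo-2-(12-phenyldodecyl)oxolane-3-carboxylate, C3 epimers | C[C@]1(CCCCCCCCCCCCc2ccccc2)C(C(=O)OCc2ccccc2)C(=O)[C@H](CC(=O)OC)O1
F4 | step 9 | (2S,5S)-5-(2-methoxy-2-oxoethyl)-2-methyl-4-oxo-2-(12-phenyldodecyl)oxolane-3-carboxylic acid, C3 epimers | C[C@]1(CCCCCCCCCCCCc2ccccc2)C(C(=O)O)C(=O)[C@H](CC(=O)OC)O1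
F5 | step 10 | methyl 2-[(2S,5S)-5-methyl-3-methylidene-5-(12-phenyldodecyl)oxolan-2-yl]acetate | C[C@]1(CCCCCCCCCCCCc2ccccc2)CC(=C)[C@H](CC(=O)OC)O1
F6 | step 10 | 2-[(2S,5S)-5-methyl-3-methylidene-5-(12-phenyldodecyl)oxolan-2-yl]acetic acid | C[C@]1(CCCCCCCCCCCCc2ccccc2)CC(=C)[C@H](CC(=O)O)O1
F7 | step 10 | (3aS,5S,6aS)-6a-(iodomethyl)-5-methyl-5-(12-phenyldodecyl)tetrahydrofuro[3,2-b]furan-2(3H)-one | C[C@]1(CCCCCCCCCCCCc2ccccc2)C[C@]2(CI)OC(=O)C[C@@H]2O1
F8 | step 6 | (4R)-4-benzyl-3-[(2S)-2-{[(2S)-14-phenyltetradecan-2-yl]oxy}pent-4-enoyl]-1,3-oxazolidin-2-one | O=C1OC[C@@H](Cc2ccccc2)N1C(=O)[C@H](CC=C)O[C@@H](C)CCCCCCCCCCCCc1ccccc1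
F9 | step 6 | (3S)-4-[(4R)-4-benzyl-2-oxo-1,3-oxazolidin-3-yl]-4-oxo-3-{[(2S)-14-phenyltetradecan-2-yl]oxy}butanal | O=C1OC[C@@H](Cc2ccccc2)N1C(=O)[C@H](CC=O)O[C@@H](C)CCCCCCCCCCCCc1ccccc1
F10 | step 6 | (3S)-4-[(4R)-4-benzyl-2-oxo-1,3-oxazolidin-3-yl]-4-oxo-3-{[(2S)-14-phenyltetradecan-2-yl]oxy}butanoic acid | O=C1OC[C@@H](Cc2ccccc2)N1C(=O)[C@H](CC(=O)O)O[C@@H](C)CCCCCCCCCCCCc1ccccc1
F11 | step 7 | 1-benzyl 4-methyl (2S)-2-{[(2S)-14-phenyltetradecan-2-yl]oxy}butanedioate | O=C(OCc1ccccc1)[C@H](CC(=O)OC)O[C@@H](C)CCCCCCCCCCCCc1ccccc1
F12 | step 2 | 11-phenylundecan-1-ol | OCCCCCCCCCCCc1ccccc1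
A1 | alternative 1 | tert-butyl{[(2R)-2,4-dimethyl-2,3-dihydrofuran-2-yl]methoxy}diphenylsilane | C[C@]1(CO[Si](c2ccccc2)(c2ccccc2)C(C)(C)C)CC(C)=CO1
A2 | alternative 1 | dichloroketene | ClC(Cl)=C=O
A3 | alternative 1 | (1R,3R,5S)-3-({[tert-butyl(diphenyl)silyl]oxy}methyl)-7,7-dichloro-3,5-dimethyl-2-oxabicyclo[3.2.0]heptan-6-one | C[C@]1(CO[Si](c3ccccc3)(c3ccccc3)C(C)(C)C)C[C@]2(C)C(=O)C(Cl)(Cl)[C@@H]2O1
A4 | alternative 2 | tert-butyl (3S)-3-hydroxy-4-methylpent-4-enoate | CC(=C)[C@@H](O)CC(=O)OC(C)(C)C
A5 | alternative 2 | (13,13-dimethoxytetradec-11-yn-1-yl)benzene | COC(C)(OC)C#CCCCCCCCCCCc1ccccc1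
A6 | alternative 2 | (3aS,5R,6aS)-5,6a-dimethyl-5-(12-phenyldodec-1-yn-1-yl)tetrahydrofuro[3,2-b]furan-2(3H)-one | C[C@]1(C#CCCCCCCCCCCc2ccccc2)C[C@]2(C)OC(=O)C[C@@H]2O1
A7 | alternative 3 | (3S,4S)-1-{[tert-butyl(dimethyl)silyl]oxy}-4,6-dimethylhept-6-ene-3,4-diol | CC(=C)C[C@](C)(O)[C@H](CCO[Si](C)(C)C(C)(C)C)O
A8 | alternative 3 | [(10E)-11-bromoundec-10-en-1-yl]benzene | Br/C=C/CCCCCCCCCc1ccccc1
A9 | alternative 3 | (2S,3S,5S)-2-(2-{[tert-butyl(dimethyl)silyl]oxy}ethyl)-3,5-dimethyl-5-[(2E)-12-phenyldodec-2-en-1-yl]oxolan-3-ol | C[C@]1(C/C=C/CCCCCCCCCc2ccccc2)C[C@](C)(O)[C@H](CCO[Si](C)(C)C(C)(C)C)O1
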